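The two bonds at C1 of the 1‑methyl‑3,4‑dihydroisoquinoline, C1–C8a and C1–CH3, are disconnected. The feature exploited is the ketimine carbon C1 of the nitrogen ring, bonded only to C8a of ring A, to N2 and to a methyl group; this is the bonding pattern of an isocyanide carbon after aryl migration and methyl coupling. One palladium‑catalysed operation thus closes the nitrogen ring and installs the methyl group. Its precursor is the (S)‑2‑isocyanopropyl biaryl with both phenols as isopropyl ethers and a triflate at C8a. This leaving group descends from the phenol oxygen of 5‑bromovanillin, so the closure site is set by the starting material and not by an electrophilic substitution choosing between C8a and C5.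

Key step: step 14

Remark on the chemistry: the target carries no descriptor for the biaryl axis, so the axis is treated as undefined and the biaryls 20 to 27 are carried without atropisomer control.

Step 1
Reactants: 1 2-bromo-5-methoxybenzaldehyde; 2 diethyl succinate
Product: 3 (E)-4-(2-bromo-5-methoxyphenyl)-3-(ethoxycarbonyl)but-3-enoic acid
Conditions: KOtBu, tBuOH, reflux; then aq. HCl
Reagents that add atoms: none
Why: Stobbe condensation, in which the succinate enolate adds to the aldehyde, lactonises and ring-opens by elimination to the (E)-alkylidene half-ester, the geometry that places the aryl group cis to the CH2CO2H arm as the next step requires.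

Step 2
Reactants: 3 (E)-4-(2-bromo-5-methoxyphenyl)-3-(ethoxycarbonyl)but-3-enoic acid
Product: 4 ethyl 4-acetoxy-8-bromo-5-methoxy-2-naphthoate
Conditions: Ac2O, NaOAc, 140 °C
Reagents that add atoms: acetic anhydride, CC(=O)OC(C)=O
Why: Intramolecular Friedel–Crafts acylation through the mixed anhydride at the only free position ortho to the side chain (activated by the neighbouring methoxy group), followed by enolisation and O-acetylation, should give the naphthyl acetate.

Step 3
Reactants: 4 ethyl 4-acetoxy-8-bromo-5-methoxy-2-naphthoate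
Product: 5 5-bromo-3-(hydroxymethyl)-8-methoxynaphthalen-1-ol
Conditions: LiAlH4, THF, 0 °C
Reagents that add atoms: none
Why: Hydride reduction takes the ester to the primary alcohol and cleaves the aryl acetate in the same operation, while an aryl bromide is not reduced at 0 °C.

Step 4
Reactants: 5 5-bromo-3-(hydroxymethyl)-8-methoxynaphthalen-1-ol
Product: 6 (8-bromo-4-isopropoxy-5-methoxynaphthalen-2-yl)methanol
Conditions: 2-bromopropane, K2CO3, DMF, 60 °C
Reagents that add atoms: 2-bromopropane, CC(C)Br
Why: Williamson ether synthesis in which carbonate deprotonates only the naphthol, so the benzylic alcohol stays free.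

Step 5
Reactants: 6 (8-bromo-4-isopropoxy-5-methoxynaphthalen-2-yl)methanol
Product: 8 1-bromo-5-isopropoxy-4-methoxy-7-methylnaphthalene, via naphthylmethyl mesylate 7 (not isolated)
Conditions: MsCl, Et3N, THF, 0 °C; then LiBHEt3 (excess), 0 °C to rt
Reagents that add atoms: none
Why: Mesylation followed by SN2 hydride displacement (reductive deoxygenation of a primary benzylic sulfonate) should give the methyl group, the aryl bromide being inert to the borohydride at this temperature.

Step 6
Reactants: 9 5-bromovanillin (3-bromo-4-hydroxy-5-methoxybenzaldehyde)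
Product: 10 3-bromo-5-methoxy-4-(triisopropylsilyloxy)benzaldehyde
Conditions: iPr3SiCl, imidazole, DMF, 40 °C
Reagents that add atoms: chlorotriisopropylsilane, CC(C)[Si](Cl)(C(C)C)C(C)C
Why: Silyl ether formation on the phenol, giving a bulky group that withstands the peracid, carbonate, Grignard and alkyllithium steps and marks the oxygen that later becomes the leaving group at C8a.

Step 7
Reactants: 10 3-bromo-5-methoxy-4-(triisopropylsilyloxy)benzaldehyde
Product: 12 3-bromo-5-methoxy-4-(triisopropylsilyloxy)phenol, via aryl formate 11 (not isolated)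
Conditions: mCPBA, CH2Cl2, rt; then Et3N, MeOH, rt
Reagents that add atoms: 3-chloroperoxybenzoic acid, OOC(=O)c1cccc(Cl)c1
Why: Baeyer–Villiger (Dakin-type) oxidation in which the electron-rich aryl group with its para oxygen migrates in preference to hydrogen, and mild methanolysis of the formate frees the phenol that becomes O6.

Step 8
Reactants: 12 3-bromo-5-methoxy-4-(triisopropylsilyloxy)phenol
Product: 13 (2-bromo-4-isopropoxy-6-methoxyphenoxy)triisopropylsilane
Conditions: 2-bromopropane, K2CO3, DMF, 50 °C
Reagents that add atoms: 2-bromopropane, CC(C)Br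
Why: Williamson ether synthesis on the only free phenol; the hindered aryl triisopropylsilyl ether tolerates carbonate in DMF.

Step 9
Reactants: 13 (2-bromo-4-isopropoxy-6-methoxyphenoxy)triisopropylsilane; 14 tert-butyl (S)-4-methyl-1,2,3-oxathiazolidine-3-carboxylate 2,2-dioxide
Product: 17 tert-butyl (S)-{1-[5-isopropoxy-3-methoxy-2-(triisopropylsilyloxy)phenyl]propan-2-yl}carbamate, via arylmagnesium bromide 15 (not isolated), via magnesium N-sulfamate 16 (not isolated)
Conditions: Mg, THF, 45 °C; then CuI (10 mol %), 14, −20 °C to rt; then 10 % aq. citric acid, rt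
Reagents that add atoms: none
Why: Magnesium insertion and copper-catalysed SN2 opening of the cyclic sulfamidate at its CH2–O carbon (alkylation of a Grignard reagent) form the aryl–CH2 bond without touching the stereocentre, which is carried over as (S) from the L-alanine-derived reagent 14, and mild acid hydrolyses the N-sulfate.

Step 10
Reactants: 17 tert-butyl (S)-{1-[5-isopropoxy-3-methoxy-2-(triisopropylsilyloxy)phenyl]propan-2-yl}carbamate; 8 1-bromo-5-isopropoxy-4-methoxy-7-methylnaphthalene
Product: 20 tert-butyl (S)-{1-[5-isopropoxy-4-(5-isopropoxy-4-methoxy-7-methylnaphthalen-1-yl)-3-methoxy-2-(triisopropylsilyloxy)phenyl]propan-2-yl}carbamate, via dilithiated carbamate 18 (not isolated), via arylzinc chloride 19 (not isolated)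
Conditions: nBuLi (2.3 equiv), THF, −20 to 0 °C; ZnCl2 (2.5 equiv), 0 °C to rt; then 8, Pd2(dba)3 (2.5 mol %), SPhos (10 mol %), 65 °C
Reagents that add atoms: none
Why: Directed ortho-metalation, in which the second equivalent of nBuLi removes the ring hydrogen flanked by the methoxy and isopropoxy groups (C7) after N–H deprotonation, followed by Negishi coupling of the derived arylzinc with the naphthyl bromide under a bulky biarylphosphine catalyst suited to hindered biaryls.

Step 11
Reactants: 20 tert-butyl (S)-{1-[5-isopropoxy-4-(5-isopropoxy-4-methoxy-7-methylnaphthalen-1-yl)-3-methoxy-2-(triisopropylsilyloxy)phenyl]propan-2-yl}carbamate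
Product: 22 (S)-6-{2-[(tert-butoxycarbonyl)amino]propyl}-4-isopropoxy-3-(5-isopropoxy-4-methoxy-7-methylnaphthalen-1-yl)-2-methoxyphenyl trifluoromethanesulfonate, via tetrabutylammonium phenoxide 21 (not isolated)
Conditions: Bu4NF, THF, 0 °C; then PhNTf2, 0 °C to rt
Reagents that add atoms: N-phenylbis(trifluoromethanesulfonimide), O=S(=O)(N(c1ccccc1)S(=O)(=O)C(F)(F)F)C(F)(F)F
Why: Fluoride cleaves the aryl silyl ether and the phenoxide is sulfonylated in the same flask (desilylative triflation), while the carbamate N–H does not react with this mild triflating agent.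

Step 12
Reactants: 22 (S)-6-{2-[(tert-butoxycarbonyl)amino]propyl}-4-isopropoxy-3-(5-isopropoxy-4-methoxy-7-methylnaphthalen-1-yl)-2-methoxyphenyl trifluoromethanesulfonate
Product: 24 (S)-6-(2-formamidopropyl)-4-isopropoxy-3-(5-isopropoxy-4-methoxy-7-methylnaphthalen-1-yl)-2-methoxyphenyl trifluoromethanesulfonate, via amine hydrochloride 23 (not isolated)
Conditions: HCl (4 M in 1,4-dioxane), CH2Cl2, 0 °C to rt; evaporate; then HCO2Et, Et3N, 55 °C
Reagents that add atoms: ethyl formate, CCOC=O
Why: Acidolysis of the tert-butyl carbamate followed by N-formylation of the liberated primary amine (aminolysis of a formate ester); the aryl triflate and the aryl ethers are stable to both stages.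

Step 13
Reactants: 24 (S)-6-(2-formamidopropyl)-4-isopropoxy-3-(5-isopropoxy-4-methoxy-7-methylnaphthalen-1-yl)-2-methoxyphenyl trifluoromethanesulfonate
Product: 25 (S)-6-(2-isocyanopropyl)-4-isopropoxy-3-(5-isopropoxy-4-methoxy-7-methylnaphthalen-1-yl)-2-methoxyphenyl trifluoromethanesulfonate
Conditions: POCl3, Et3N, CH2Cl2, −20 to 0 °C
Reagents that add atoms: none
Why: Dehydration of the secondary formamide with POCl3 and a tertiary amine (Ugi isocyanide synthesis) proceeds at or below 0 °C without affecting the stereocentre or the triflate.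

Step 14
Reactants: 25 (S)-6-(2-isocyanopropyl)-4-isopropoxy-3-(5-isopropoxy-4-methoxy-7-methylnaphthalen-1-yl)-2-methoxyphenyl trifluoromethanesulfonate
Product: 26 (S)-6-isopropoxy-7-(5-isopropoxy-4-methoxy-7-methylnaphthalen-1-yl)-8-methoxy-1,3-dimethyl-3,4-dihydroisoquinoline
Conditions: Pd(OAc)2 (5 mol %), Xantphos (6 mol %), trimethylboroxine (1.0 equiv), K2CO3 (3 equiv), degassed 1,4-dioxane, 95 °C, 25 added over 6 h
Reagents that add atoms: trimethylboroxine, CB1OB(C)OB(C)O1
Why: Proposed new method: zerovalent palladium, formed in the flask from Pd(OAc)2 and Xantphos, adds oxidatively to the C8a–OTf bond, the tethered isocyanide carbon binds to the metal and the aryl group migrates onto it (1,1-insertion) to give a cyclic imidoyl complex of divalent palladium, which accepts a methyl group from the carbonate-activated boroxine and reductively eliminates the C1–CH3 bond. The closest known reaction type is the palladium-catalysed imidoylative cross-coupling, in which an isocyanide inserts into an aryl–palladium bond and the imidoyl complex is coupled with an organometallic partner; new here are the delivery of the isocyanide from within the same molecule and the use of a methylboron reagent. The nitrogen ring closes in a formally 6-endo-dig mode, the C8a–C1 bond forming as the aryl carbon migrates to the isocyanide carbon whose nitrogen is already tied to C3 and C4. No stereocentre is created, and C3 is not acidic under carbonate, so its (S) configuration should be retained. The step needs site selectivity (C8a, not C5) and single insertion: the first is fixed by the position of the triflate, the second is favoured by slow addition at high dilution, which keeps free isocyanide scarce while the pendant one stays close to the metal.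

Step 15
Reactants: 26 (S)-6-isopropoxy-7-(5-isopropoxy-4-methoxy-7-methylnaphthalen-1-yl)-8-methoxy-1,3-dimethyl-3,4-dihydroisoquinoline
Product: 27 (S)-7-(5-hydroxy-4-methoxy-7-methylnaphthalen-1-yl)-8-methoxy-1,3-dimethyl-3,4-dihydroisoquinolin-6-ol
Conditions: BCl3 (6 equiv), CH2Cl2, −78 to 0 °C; then MeOH; aq. NaHCO3
Reagents that add atoms: none
Why: Lewis acid dealkylation, in which BCl3 cleaves secondary (isopropyl) aryl ethers far faster than methyl ethers at or below 0 °C, should release both phenols and leave both methoxy groups, the excess reagent compensating for coordination to the imine nitrogen.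

Compound list

1 | 2-bromo-5-methoxybenzaldehyde | COc1ccc(Br)c(C=O)c1 | starting material
2 | diethyl succinate | CCOC(=O)CCC(=O)OCC | starting material
3 | (E)-4-(2-bromo-5-methoxyphenyl)-3-(ethoxycarbonyl)but-3-enoic acid | CCOC(=O)/C(CC(=O)O)=C/c1cc(OC)ccc1Br | intermediate
4 | ethyl 4-acetoxy-8-bromo-5-methoxy-2-naphthoate | CCOC(=O)c1cc(OC(C)=O)c2c(OC)ccc(Br)c2c1 | intermediate
5 | 5-bromo-3-(hydroxymethyl)-8-methoxynaphthalen-1-ol | OCc1cc(O)c2c(OC)ccc(Br)c2c1 | intermediate
6 | (8-bromo-4-isopropoxy-5-methoxynaphthalen-2-yl)methanol | OCc1cc(OC(C)C)c2c(OC)ccc(Br)c2c1 | intermediate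
7 | (8-bromo-4-isopropoxy-5-methoxynaphthalen-2-yl)methyl methanesulfonate | CS(=O)(=O)OCc1cc(OC(C)C)c2c(OC)ccc(Br)c2c1 | intermediate
8 | 1-bromo-5-isopropoxy-4-methoxy-7-methylnaphthalene | Cc1cc(OC(C)C)c2c(OC)ccc(Br)c2c1 | intermediate
9 | 5-bromovanillin (3-bromo-4-hydroxy-5-methoxybenzaldehyde) | COc1cc(C=O)cc(Br)c1O | starting material
10 | 3-bromo-5-methoxy-4-(triisopropylsilyloxy)benzaldehyde | COc1cc(C=O)cc(Br)c1O[Si](C(C)C)(C(C)C)C(C)C | intermediate
11 | 3-bromo-5-methoxy-4-(triisopropylsilyloxy)phenyl formate | COc1cc(OC=O)cc(Br)c1O[Si](C(C)C)(C(C)C)C(C)C | intermediate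
12 | 3-bromo-5-methoxy-4-(triisopropylsilyloxy)phenol | COc1cc(O)cc(Br)c1O[Si](C(C)C)(C(C)C)C(C)C | intermediate
13 | (2-bromo-4-isopropoxy-6-methoxyphenoxy)triisopropylsilane | COc1cc(OC(C)C)cc(Br)c1O[Si](C(C)C)(C(C)C)C(C)C | intermediate
14 | tert-butyl (S)-4-methyl-1,2,3-oxathiazolidine-3-carboxylate 2,2-dioxide (cyclic sulfamidate of N-Boc-L-alaninol) | C[C@H]1COS(=O)(=O)N1C(=O)OC(C)(C)C | starting material
15 | [5-isopropoxy-3-methoxy-2-(triisopropylsilyloxy)phenyl]magnesium bromide | COc1cc(OC(C)C)cc([Mg]Br)c1O[Si](C(C)C)(C(C)C)C(C)C | intermediate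
16 | bromomagnesium (S)-N-(tert-butoxycarbonyl)-N-{1-[5-isopropoxy-3-methoxy-2-(triisopropylsilyloxy)phenyl]propan-2-yl}sulfamate | COc1cc(OC(C)C)cc(C[C@H](C)N(C(=O)OC(C)(C)C)S(=O)(=O)O[Mg]Br)c1O[Si](C(C)C)(C(C)C)C(C)C | intermediate
17 | tert-butyl (S)-{1-[5-isopropoxy-3-methoxy-2-(triisopropylsilyloxy)phenyl]propan-2-yl}carbamate | COc1cc(OC(C)C)cc(C[C@H](C)NC(=O)OC(C)(C)C)c1O[Si](C(C)C)(C(C)C)C(C)C | intermediate
18 | N,C-dilithio derivative of 17 (lithium on nitrogen and on the ring carbon between the methoxy and isopropoxy groups) | COc1c([Li])c(OC(C)C)cc(C[C@H](C)N([Li])C(=O)OC(C)(C)C)c1O[Si](C(C)C)(C(C)C)C(C)C | intermediate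
19 | bis(chlorozinc) derivative of 17 (zinc on nitrogen and on the ring carbon between the methoxy and isopropoxy groups) | COc1c([Zn]Cl)c(OC(C)C)cc(C[C@H](C)N([Zn]Cl)C(=O)OC(C)(C)C)c1O[Si](C(C)C)(C(C)C)C(C)C | intermediate
20 | tert-butyl (S)-{1-[5-isopropoxy-4-(5-isopropoxy-4-methoxy-7-methylnaphthalen-1-yl)-3-methoxy-2-(triisopropylsilyloxy)phenyl]propan-2-yl}carbamate | COc1c(-c2ccc(OC)c3c(OC(C)C)cc(C)cc23)c(OC(C)C)cc(C[C@H](C)NC(=O)OC(C)(C)C)c1O[Si](C(C)C)(C(C)C)C(C)C | intermediate
21 | tetrabutylammonium (S)-6-{2-[(tert-butoxycarbonyl)amino]propyl}-4-isopropoxy-3-(5-isopropoxy-4-methoxy-7-methylnaphthalen-1-yl)-2-methoxyphenolate | COc1c(-c2ccc(OC)c3c(OC(C)C)cc(C)cc23)c(OC(C)C)cc(C[C@H](C)NC(=O)OC(C)(C)C)c1[O-].CCCC[N+](CCCC)(CCCC)CCCC | intermediate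
22 | (S)-6-{2-[(tert-butoxycarbonyl)amino]propyl}-4-isopropoxy-3-(5-isopropoxy-4-methoxy-7-methylnaphthalen-1-yl)-2-methoxyphenyl trifluoromethanesulfonate | COc1c(-c2ccc(OC)c3c(OC(C)C)cc(C)cc23)c(OC(C)C)cc(C[C@H](C)NC(=O)OC(C)(C)C)c1OS(=O)(=O)C(F)(F)F | intermediate
23 | (S)-6-(2-aminopropyl)-4-isopropoxy-3-(5-isopropoxy-4-methoxy-7-methylnaphthalen-1-yl)-2-methoxyphenyl trifluoromethanesulfonate hydrochloride | COc1c(-c2ccc(OC)c3c(OC(C)C)cc(C)cc23)c(OC(C)C)cc(C[C@H](C)N)c1OS(=O)(=O)C(F)(F)F.Cl | intermediate
24 | (S)-6-(2-formamidopropyl)-4-isopropoxy-3-(5-isopropoxy-4-methoxy-7-methylnaphthalen-1-yl)-2-methoxyphenyl trifluoromethanesulfonate | COc1c(-c2ccc(OC)c3c(OC(C)C)cc(C)cc23)c(OC(C)C)cc(C[C@H](C)NC=O)c1OS(=O)(=O)C(F)(F)F | intermediate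
25 | (S)-6-(2-isocyanopropyl)-4-isopropoxy-3-(5-isopropoxy-4-methoxy-7-methylnaphthalen-1-yl)-2-methoxyphenyl trifluoromethanesulfonate | COc1c(-c2ccc(OC)c3c(OC(C)C)cc(C)cc23)c(OC(C)C)cc(C[C@H](C)[N+]#[C-])c1OS(=O)(=O)C(F)(F)F | intermediate
26 | (S)-6-isopropoxy-7-(5-isopropoxy-4-methoxy-7-methylnaphthalen-1-yl)-8-methoxy-1,3-dimethyl-3,4-dihydroisoquinoline | COc1c2c(cc(OC(C)C)c1-c1ccc(OC)c3c(OC(C)C)cc(C)cc13)C[C@H](C)N=C2C | intermediate
27 | (S)-7-(5-hydroxy-4-methoxy-7-methylnaphthalen-1-yl)-8-methoxy-1,3-dimethyl-3,4-dihydroisoquinolin-6-ol | COc1c2c(cc(O)c1-c1ccc(OC)c3c(O)cc(C)cc13)C[C@H](C)N=C2C | target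

Total step count: 15.
Longest linear sequence: 11 steps (steps 1 to 5, then steps 10 to 15, from 2-bromo-5-methoxybenzaldehyde 1).

Steps most likely to fail

Step 14 (proposed new method). The pendant isocyanide may not reach the palladium centre that carries the aryl group, so that isocyanide adds between molecules and oligomerises on the metal, or a methyl group is transferred to C8a before insertion. The fallback uses known chemistry, sets out from 22 and returns at 26. Stille coupling of triflate 22 with tributyl(1-ethoxyvinyl)stannane (Pd(PPh3)4, LiCl, 1,4-dioxane, 100 °C) should give the enol ether tert-butyl (S)-{1-[2-(1-ethoxyvinyl)-5-isopropoxy-4-(5-isopropoxy-4-methoxy-7-methylnaphthalen-1-yl)-3-methoxyphenyl]propan-2-yl}carbamate F1. Dilute aqueous HCl in THF hydrolyses it to the aryl methyl ketone tert-butyl (S)-{1-[2-acetyl-5-isopropoxy-4-(5-isopropoxy-4-methoxy-7-methylnaphthalen-1-yl)-3-methoxyphenyl]propan-2-yl}carbamate F2. HCl in 1,4-dioxane then removes the carbamate to give (S)-1-[6-(2-aminopropyl)-4-isopropoxy-3-(5-isopropoxy-4-methoxy-7-methylnaphthalen-1-yl)-2-methoxyphenyl]ethan-1-one hydrochloride F3, and neutralisation with aqueous NaHCO3 lets the amine condense with the ortho acetyl group to the cyclic ketimine 26. Here C1 and its methyl arrive together as an acetyl group and the C1=N bond is made last; the closure site is still fixed by the triflate.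

Step 10. Transmetalation and reductive elimination at the doubly ortho-substituted arylzinc may be slow, so that the catalyst decays and protonated arene 17 is returned. The fallback reverses the polarity of the coupling, sets out from 17 (through its dilithio form 18) and from 8, and returns at 20. Quenching 18 with I2 (THF, −78 °C; thiosulfate work-up) should give tert-butyl (S)-{1-[4-iodo-5-isopropoxy-3-methoxy-2-(triisopropylsilyloxy)phenyl]propan-2-yl}carbamate F4. Bromide 8 is borylated (B2pin2, Pd2(dba)3, XPhos, KOAc, 1,4-dioxane, 90 °C) to 2-(5-isopropoxy-4-methoxy-7-methylnaphthalen-1-yl)-4,4,5,5-tetramethyl-1,3,2-dioxaborolane F5. Suzuki–Miyaura coupling of F4 with F5 (Pd(OAc)2, SPhos, K3PO4, toluene/water, 90 °C) then gives 20, with the less hindered naphthyl partner as the nucleophile.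

Step 9. The hindered ortho-silyloxy arylmagnesium reagent may attack the carbamate carbonyl or the sulfur of 14 instead of carbon, or the silyl group may migrate from oxygen to the metalated carbon. The fallback exchanges the roles of the partners, sets out from 13 and 14, and returns at 17. NaI in acetone opens 14 at the CH2 carbon to sodium (S)-N-(tert-butoxycarbonyl)-N-(1-iodopropan-2-yl)sulfamate F6, which aqueous citric acid hydrolyses to tert-butyl (S)-(1-iodopropan-2-yl)carbamate F7. Zinc dust in DMF inserts to give (S)-{2-[(tert-butoxycarbonyl)amino]propyl}zinc iodide F8. Negishi coupling of F8 with aryl bromide 13 (Pd2(dba)3, SPhos, DMF, 50 °C) should give 17, the aryl unit now being the electrophile and no aryl–metal species ortho to the silyl ether being formed.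

Further compounds

F1 | step 14 | tert-butyl (S)-{1-[2-(1-ethoxyvinyl)-5-isopropoxy-4-(5-isopropoxy-4-methoxy-7-methylnaphthalen-1-yl)-3-methoxyphenyl]propan-2-yl}carbamate | CCOC(=C)c1c(OC)c(-c2ccc(OC)c3c(OC(C)C)cc(C)cc23)c(OC(C)C)cc1C[C@H](C)NC(=O)OC(C)(C)C
F2 | step 14 | tert-butyl (S)-{1-[2-acetyl-5-isopropoxy-4-(5-isopropoxy-4-methoxy-7-methylnaphthalen-1-yl)-3-methoxyphenyl]propan-2-yl}carbamate | CC(=O)c1c(OC)c(-c2ccc(OC)c3c(OC(C)C)cc(C)cc23)c(OC(C)C)cc1C[C@H](C)NC(=O)OC(C)(C)C
F3 | step 14 | (S)-1-[6-(2-aminopropyl)-4-isopropoxy-3-(5-isopropoxy-4-methoxy-7-methylnaphthalen-1-yl)-2-methoxyphenyl]ethan-1-one hydrochloride | CC(=O)c1c(OC)c(-c2ccc(OC)c3c(OC(C)C)cc(C)cc23)c(OC(C)C)cc1C[C@H](C)N.Cl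
F4 | step 10 | tert-butyl (S)-{1-[4-iodo-5-isopropoxy-3-methoxy-2-(triisopropylsilyloxy)phenyl]propan-2-yl}carbamate | COc1c(I)c(OC(C)C)cc(C[C@H](C)NC(=O)OC(C)(C)C)c1O[Si](C(C)C)(C(C)C)C(C)C
F5 | step 10 | 2-(5-isopropoxy-4-methoxy-7-methylnaphthalen-1-yl)-4,4,5,5-tetramethyl-1,3,2-dioxaborolane | Cc1cc(OC(C)C)c2c(OC)ccc(B3OC(C)(C)C(C)(C)O3)c2c1
F6 | step 9 | sodium (S)-N-(tert-butoxycarbonyl)-N-(1-iodopropan-2-yl)sulfamate | C[C@@H](CI)N(C(=O)OC(C)(C)C)S(=O)(=O)[O-].[Na+]
F7 | step 9 | tert-butyl (S)-(1-iodopropan-2-yl)carbamate | C[C@@H](CI)NC(=O)OC(C)(C)C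
F8 | step 9 | (S)-{2-[(tert-butoxycarbonyl)amino]propyl}zinc iodide | C[C@@H](C[Zn]I)NC(=O)OC(C)(C)C
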